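The rate constants are those of an exercise, and the outcome is calculated.

The solid substrate of this flask is charged at 0.50 M, but starting material stands in solution up to 0.18 M, and it meets a gas that saturates at 67 mM.

    starting material + dissolved gas → target (k1 = 1.2 /M/min)
    gas phase ⇌ dissolved gas, rate k2*(csat - [dissolved gas]) (k2 = 2.6 /min, csat = 67 mM)
    dissolved gas + target → over-reacted product (k3 = 0.22 /M/min)
    solid substrate ⇌ starting material, rate k4*(cs4 - [starting material]) while solid is left; crystals form when [starting material] > cs4 (cs4 = 0.18 M, k4 = 0.053 /min)
    dissolved gas + protic impurity → quenched reagent (k5 = 0.11 /M/min)

solid substrate 0.50 M; gas phase 67 mM (held); protic impurity 0.250 M; time 30 min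

- as a solid, counted per litre of solution: solid substrate
- at the start none of the gas is dissolved
- at the start none of the solid substrate is in solution
- run time (flask): 30 min

* amount of target at 30 min, in percent of the solid substrate charged
* the change that raises the amount of target at 30 min, in percent of the solid substrate charged most ("none" if none brings more than 2 percentage points) (epsilon / beta / eta / alpha / none)
* amount of target at 30 min, in percent of the solid substrate charged, after epsilon

- epsilon: doubling the dissolution coefficient of step 4, all else as stated
- beta: doubling the solubility in step 4, all else as stated
- eta: doubling the transfer coefficient of step 2, all else as stated
- alpha: doubling the saturation concentration of gas phase, all else as stated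

A reckoning by hand compares rates at one moment. Transfer renews dissolved gas at 2.6 /min, against 0.243 /min for the pull of the two reactions with starting material at its solubility and protic impurity as charged, so [dissolved gas] is taken as 67 mM. The reaction to target is then pseudo-first-order in starting material, with 0.0804 /min. Dissolving into an empty solution delivers 57.2% of the charge by 30 min, so solid remains up to that time. [Starting material] therefore climbs, on a time scale of 7.50 min, to 0.0715 M, the standing level: solubility times dissolution coefficient, divided by the sum of that coefficient and the pseudo-first-order constant, where dissolving pays exactly what the reaction takes. That is 14.3% of the charge.

The standing rate is 0.00575 M/min. Multiplied by the whole 30 min, it gives a turnover of 34.5% of the charge. Counting the climb shortens the effective time by the time scale and gives 25.9%. The two part, and the first cheats: it credits the full rate to minutes when [starting material] is still low. Over-reaction removes target at 0.0147 /min over a mean age of 11.2 min, so 84.7% survives and the reckoning gives 21.9%. By the same reckoning, doubling the solubility gives 43.8%, epsilon gives 33.8%, and alpha gives 25.0%.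

The forecast gives 21.4% (from 19.5% to 23.5%), chooses beta, and puts epsilon at 32.6% (from 29.5% to 35.5%), on the grounds of “slow dissolution feeding a starting-material level”. The reckoning above stands slightly higher on both numbers and makes the same choice.

The simulation gives 21.4%, and 32.8% after epsilon. The best change is beta, with 21 percentage points.

In the flask, starting material reads 14.4% of the charge at 30.0 min, against a reckoned standing level of 14.3%. The low solubility is the main reason for the shortfall: without it, target reaches 68.3% instead of 21.4%. The expression for the standing level holds no amount of solid substrate charged, and solid is still left in the neighbour with 1.2 M of solid substrate, so there 0.0715 M is 5.96% of that charge, and that neighbour reads 6.00% at 30.0 min. That neighbour holds 0.107 M of target, against 0.107 M in the flask.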